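## Retrosynthetic overview

- Cutting the aryl–CH2 bond of the open-chain precursor (Friedel–Crafts direction) leaves methyl 2,3,4-trihydroxybenzoate (1) and (2E,6E)-farnesol (2); their union 3 is carried as triacetate 4.
- Both carbocycles and all four stereocentres are traced back to achiral triene 4 in one acid-catalysed cascade: ring A closes first (C4–C5 bond), ring B second (C9–C10 bond), giving drim-8-yl cation 5.
- The rearranged (4,9-friedo-drimane) skeleton comes from 5, without isolation, by four 1,2-shifts (H, CH3, H, CH3) through cations 6, 7 and 8 to C4 cation 9; loss of a proton from the methyl group left on C4 gives exocyclic alkene 10.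
- Removal of the three acetyl groups from 10 gives the target 11.

Numbering: ring carbons C1–C10 as in drimane; C11 is the benzylic CH2 on C9; β is the face of the angular 10-CH3 in 5, α the opposite face; Ar = 2,3,4-triacetoxy-5-(methoxycarbonyl)phenyl.

Assumption: the (S,S) acid catalyst is taken to give the natural drimane series (5α-H, 10β-CH3); if induction is opposite, the (R,R) catalyst is used. The enantiomer ratio from step 3 is raised to a single enantiomer by recrystallisation of 10 or chiral-phase HPLC.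

## Route

Step 1
Reactants: 1 methyl 2,3,4-trihydroxybenzoate; 2 (2E,6E)-farnesol [(2E,6E)-3,7,11-trimethyldodeca-2,6,10-trien-1-ol]
Product: 3 methyl 2,3,4-trihydroxy-5-[(2E,6E)-3,7,11-trimethyldodeca-2,6,10-trien-1-yl]benzoate
Conditions: acidic Al2O3, 1 (2 equiv), ClCH2CH2Cl, 80 °C, Ar
Reagents that add atoms: none
Why: Friedel–Crafts C-allylation of a phenol with an allylic alcohol on acidic alumina: the surface-bound 4-phenoxide delivers the farnesyl cation to its only free ortho carbon, C5 (also para to 2-OH and meta to the ester), the 2E geometry is kept because the allyl cation is captured at its primary end, and no stereocentre is created.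

Step 2
Reactants: 3 methyl 2,3,4-trihydroxy-5-[(2E,6E)-3,7,11-trimethyldodeca-2,6,10-trien-1-yl]benzoate
Product: 4 methyl 2,3,4-triacetoxy-5-[(2E,6E)-3,7,11-trimethyldodeca-2,6,10-trien-1-yl]benzoate
Conditions: Ac2O (4 equiv), pyridine, 4-(dimethylamino)pyridine (5 mol%), CH2Cl2, 0 °C to rt, Ar
Reagents that add atoms: acetic anhydride CC(=O)OC(C)=O
Why: DMAP-catalysed O-acylation of all three phenols; the acetates make the oxygen ortho to the side chain non-nucleophilic and the ring electron-poor, which blocks chroman formation and Friedel–Crafts (indane) closure in step 3, and no stereocentre is involved.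

Step 3
Reactants: 4 methyl 2,3,4-triacetoxy-5-[(2E,6E)-3,7,11-trimethyldodeca-2,6,10-trien-1-yl]benzoate
Product: 10 methyl 2,3,4-triacetoxy-5-{[(1R,2S,4aS,8aS)-1,2,4a-trimethyl-5-methylidenedecahydronaphthalen-1-yl]methyl}benzoate, via drim-8-yl cation 5 (not isolated), via C9 cation 6 (not isolated), via C10 cation 7 (not isolated), via C5 cation 8 (not isolated), via C4 cation 9 (not isolated)
Conditions: (S,S)-{[3,3'-(3,5-(CF3)2C6H3)2-BINOL]P(=NSO2CF3)}2NH (5 mol%), (CF3)3COH/CH2Cl2 (1:1), −30 °C, to ca. 80% conversion; Et3N; AgNO3/SiO2 chromatography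
Reagents that add atoms: none
Why: Proposed new method: the confined chiral acid protonates the terminal trisubstituted alkene of chair–chair-folded 4 and closes ring A then ring B in one enantioface-selective head-to-tail cationic polyene cyclization (the catalyst pocket fixes the absolute sense at the first ring closure, the two E-alkenes fix 5α-H/9α-H/10β-CH3 in 5), and since the acetates leave no internal O- or aryl nucleophile and neither the perfluoro alcohol nor the imidodiphosphorimidate anion is a competent base, 5 should live long enough for four stereospecific, suprafacial, mutually antiperiplanar 1,2-shifts (H-9α to C8, 10β-CH3 to C9, H-5α to C10, 4β-CH3 to C5) that set 8S, 9R, 10S and 5S and carry the charge to C4, the position most remote from the electron-poor aryl ester, where the bulky anion removes an unhindered proton of the remaining 4-methyl group (axial H-3 is screened by the angular 5-CH3; only the C8 and C4 cations carry such a methyl group, and the 8-methylidene drimane from the C8 exit is re-protonated back into the sequence) to give the exocyclic alkene and return the proton to the catalyst; closest known reaction types are the imidodiphosphorimidate-catalysed enantioselective proton-initiated cyclization of homofarnesol-type polyenes in fluorinated alcohols, confined-acid alkene protonation/Wagner–Meerwein shift/deprotonation, and the BF3-mediated 1,2-hydride/1,2-methyl (friedo) rearrangement of 8-drimanyl cations.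

Step 4
Reactants: 10 methyl 2,3,4-triacetoxy-5-{[(1R,2S,4aS,8aS)-1,2,4a-trimethyl-5-methylidenedecahydronaphthalen-1-yl]methyl}benzoate
Product: 11 methyl 2,3,4-trihydroxy-5-{[(1R,2S,4aS,8aS)-1,2,4a-trimethyl-5-methylidenedecahydronaphthalen-1-yl]methyl}benzoate (CNP0162211.1)
Conditions: K2CO3 (0.3 equiv), degassed MeOH, 0 °C, Ar; AcOH quench
Reagents that add atoms: none
Why: base-catalysed transesterification (Zemplén-type methanolysis) cleaves the three activated aryl acetates while the methyl ester only exchanges with the solvent it already matches; the alkene and the four stereocentres are untouched under these non-acidic conditions, and air is excluded to protect the pyrogallol.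

## Compound list

1 | methyl 2,3,4-trihydroxybenzoate | COC(=O)c1ccc(O)c(O)c1O | starting material
2 | (2E,6E)-farnesol | OC/C=C(C)/CC/C=C(C)/CCC=C(C)C | starting material
3 | methyl 2,3,4-trihydroxy-5-[(2E,6E)-3,7,11-trimethyldodeca-2,6,10-trien-1-yl]benzoate | COC(=O)c1cc(C/C=C(C)/CC/C=C(C)/CCC=C(C)C)c(O)c(O)c1O | intermediate
4 | methyl 2,3,4-triacetoxy-5-[(2E,6E)-3,7,11-trimethyldodeca-2,6,10-trien-1-yl]benzoate | COC(=O)c1cc(C/C=C(C)/CC/C=C(C)/CCC=C(C)C)c(OC(C)=O)c(OC(C)=O)c1OC(C)=O | intermediate
5 | drim-8-yl cation: trans-decalin, cation at C8 (bearing CH3), 9α-H, 9β-CH2Ar, 10β-CH3, 5α-H, 4,4-(CH3)2 | C[C+]1CC[C@H]2C(C)(C)CCC[C@]2(C)[C@H]1Cc1cc(C(=O)OC)c(OC(C)=O)c(OC(C)=O)c1OC(C)=O | intermediate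
6 | C9 cation: 8α-H, 8β-CH3, cation at C9 (bearing CH2Ar), 10β-CH3, 5α-H, 4,4-(CH3)2 | C[C@H]1CC[C@H]2C(C)(C)CCC[C@]2(C)[C+]1Cc1cc(C(=O)OC)c(OC(C)=O)c(OC(C)=O)c1OC(C)=O | intermediate
7 | C10 cation: 8β-CH3, 9β-CH3, 9α-CH2Ar, cation at C10, 5α-H, 4,4-(CH3)2 | C[C@H]1CC[C@H]2C(C)(C)CCC[C+]2[C@]1(C)Cc1cc(C(=O)OC)c(OC(C)=O)c(OC(C)=O)c1OC(C)=O | intermediate
8 | C5 cation: 8β-CH3, 9β-CH3, 9α-CH2Ar, 10α-H, cation at C5, 4,4-(CH3)2 | C[C@H]1CC[C+]2C(C)(C)CCC[C@H]2[C@]1(C)Cc1cc(C(=O)OC)c(OC(C)=O)c(OC(C)=O)c1OC(C)=O | intermediate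
9 | C4 cation: 5β-CH3, 8β-CH3, 9β-CH3, 9α-CH2Ar, 10α-H, cation at C4 (bearing one CH3) | C[C+]1CCC[C@H]2[C@](C)(Cc3cc(C(=O)OC)c(OC(C)=O)c(OC(C)=O)c3OC(C)=O)[C@@H](C)CC[C@]12C | intermediate
10 | methyl 2,3,4-triacetoxy-5-{[(1R,2S,4aS,8aS)-1,2,4a-trimethyl-5-methylidenedecahydronaphthalen-1-yl]methyl}benzoate (5S,8S,9R,10S; trans-decalin; exocyclic C4=CH2) | C=C1CCC[C@H]2[C@](C)(Cc3cc(C(=O)OC)c(OC(C)=O)c(OC(C)=O)c3OC(C)=O)[C@@H](C)CC[C@]12C | intermediate
11 | methyl 2,3,4-trihydroxy-5-{[(1R,2S,4aS,8aS)-1,2,4a-trimethyl-5-methylidenedecahydronaphthalen-1-yl]methyl}benzoate | C=C1CCC[C@H]2[C@](C)(Cc3cc(C(=O)OC)c(O)c(O)c3O)[C@@H](C)CC[C@]12C | target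

## Step count and weak points

Total steps: 4. Longest linear sequence: 4 steps (1 or 2 to 11).

Steps most likely to fail:

**Step 3 (highest risk).** Such cations usually stop after two shifts as the 5(10)-ene or leave early as drimenes. The exocyclic alkene of 10 can also be re-protonated and drift to the endocyclic 3-ene, and the enantiomer ratio may be moderate. A modest yield of 10 in a mixture of alkene isomers is the realistic expectation.

Fallback: separate ring formation from the backbone rearrangement and make the final proton loss irreversible. Setting out from 4, ring closure alone is run with the enantiomer of the Lewis-acid-assisted chiral Brønsted acid 2-(2-fluorobenzyloxy)-2'-hydroxy-1,1'-binaphthyl·SnCl4 that gives the same absolute series (toluene, −78 °C, then CF3CO2H/SnCl4 to finish ring B). Its basic tin aryloxide counter-ion stops the sequence at the drimane stage and gives the drimene methyl 2,3,4-triacetoxy-5-[(5α-H,9α-H,10β-CH3)-drim-7-en-11-yl]benzoate F1, together with its 8-methylidene isomer. HCl gas (CH2Cl2, −78 °C) converts this alkene mixture into the tertiary chloride methyl 2,3,4-triacetoxy-5-[(8α-chloro-5α-H,9α-H,10β-CH3)-driman-11-yl]benzoate F2. F2 is ionised with AgSbF6 in CH2Cl2 containing 10 vol% (CF3)2CHOH at −60 °C in the presence of 2,6-di-tert-butyl-4-methylpyridine, which regenerates cation 5 under aprotic conditions. No acid accumulates, so an alkene once formed is not re-protonated. The hindered base can take only methyl protons, which are on offer only at cation 5 and at cation 9. The 8-methylidene drimane from 5 is returned to F2 with HCl and cycled again, so the material is funnelled to 10, where the route is rejoined.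

**Step 1.** The ester-bearing pyrogallol is a deactivated, strongly adsorbed arene; conversion may be low and acid may cyclise the product to a chroman.

Fallback: build the aryl–CH2 bond by cross-coupling instead. Setting out from 1, bromination at the same activated position (NBS, MeCN, 0 °C) gives methyl 5-bromo-2,3,4-trihydroxybenzoate F3. Acetylation (Ac2O, pyridine) gives methyl 2,3,4-triacetoxy-5-bromobenzoate F4. Miyaura borylation (B2pin2, PdCl2(dppf) as divalent palladium precatalyst, KOAc, dioxane, 80 °C) gives methyl 2,3,4-triacetoxy-5-(4,4,5,5-tetramethyl-1,3,2-dioxaborolan-2-yl)benzoate F5. Allyl–aryl Suzuki–Miyaura coupling of F5 with commercial (2E,6E)-farnesyl bromide (Pd(PPh3)4 as zerovalent palladium catalyst, CsF, THF, 50 °C) joins the aryl group to the unsubstituted allyl terminus with the E geometry kept. This gives 4 directly, bypassing 3.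

**Step 4.** The free pyrogallol is easily oxidised by air under basic conditions.

Fallback: change the protecting group to one removed at neutral pH. Setting out from 3, allyl chloroformate/pyridine (CH2Cl2, 0 °C) gives methyl 2,3,4-tris(allyloxycarbonyloxy)-5-[(2E,6E)-3,7,11-trimethyldodeca-2,6,10-trien-1-yl]benzoate F6. The step 3 conditions applied to F6 lead through the tris(allyl carbonate) analogues of the five cations, none isolated: drim-8-yl cation F7, C9 cation F8, C10 cation F9, C5 cation F10 and C4 cation F11. They end at methyl 2,3,4-tris(allyloxycarbonyloxy)-5-{[(1R,2S,4aS,8aS)-1,2,4a-trimethyl-5-methylidenedecahydronaphthalen-1-yl]methyl}benzoate F12. Pd(PPh3)4 (zerovalent palladium) with HCO2H/Et3N in THF at rt then frees the three phenols from F12 without free base and gives 11.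

## Further compounds

F1 | step 3 | methyl 2,3,4-triacetoxy-5-[(5α-H,9α-H,10β-CH3)-drim-7-en-11-yl]benzoate | CC1=CC[C@H]2C(C)(C)CCC[C@]2(C)[C@H]1Cc1cc(C(=O)OC)c(OC(C)=O)c(OC(C)=O)c1OC(C)=O
F2 | step 3 | methyl 2,3,4-triacetoxy-5-[(8α-chloro-5α-H,9α-H,10β-CH3)-driman-11-yl]benzoate | C[C@@]1(Cl)CC[C@H]2C(C)(C)CCC[C@]2(C)[C@H]1Cc1cc(C(=O)OC)c(OC(C)=O)c(OC(C)=O)c1OC(C)=O
F3 | step 1 | methyl 5-bromo-2,3,4-trihydroxybenzoate | COC(=O)c1cc(Br)c(O)c(O)c1O
F4 | step 1 | methyl 2,3,4-triacetoxy-5-bromobenzoate | COC(=O)c1cc(Br)c(OC(C)=O)c(OC(C)=O)c1OC(C)=O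
F5 | step 1 | methyl 2,3,4-triacetoxy-5-(4,4,5,5-tetramethyl-1,3,2-dioxaborolan-2-yl)benzoate | COC(=O)c1cc(B2OC(C)(C)C(C)(C)O2)c(OC(C)=O)c(OC(C)=O)c1OC(C)=O
F6 | step 4 | methyl 2,3,4-tris(allyloxycarbonyloxy)-5-[(2E,6E)-3,7,11-trimethyldodeca-2,6,10-trien-1-yl]benzoate | COC(=O)c1cc(C/C=C(C)/CC/C=C(C)/CCC=C(C)C)c(OC(=O)OCC=C)c(OC(=O)OCC=C)c1OC(=O)OCC=C
F7 | step 4 | drim-8-yl cation as 5 but each OAc replaced by OC(=O)OCH2CH=CH2 | C[C+]1CC[C@H]2C(C)(C)CCC[C@]2(C)[C@H]1Cc1cc(C(=O)OC)c(OC(=O)OCC=C)c(OC(=O)OCC=C)c1OC(=O)OCC=C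
F8 | step 4 | C9 cation as 6 but each OAc replaced by OC(=O)OCH2CH=CH2 | C[C@H]1CC[C@H]2C(C)(C)CCC[C@]2(C)[C+]1Cc1cc(C(=O)OC)c(OC(=O)OCC=C)c(OC(=O)OCC=C)c1OC(=O)OCC=C
F9 | step 4 | C10 cation as 7 but each OAc replaced by OC(=O)OCH2CH=CH2 | C[C@H]1CC[C@H]2C(C)(C)CCC[C+]2[C@]1(C)Cc1cc(C(=O)OC)c(OC(=O)OCC=C)c(OC(=O)OCC=C)c1OC(=O)OCC=C
F10 | step 4 | C5 cation as 8 but each OAc replaced by OC(=O)OCH2CH=CH2 | C[C@H]1CC[C+]2C(C)(C)CCC[C@H]2[C@]1(C)Cc1cc(C(=O)OC)c(OC(=O)OCC=C)c(OC(=O)OCC=C)c1OC(=O)OCC=C
F11 | step 4 | C4 cation as 9 but each OAc replaced by OC(=O)OCH2CH=CH2 | C[C+]1CCC[C@H]2[C@](C)(Cc3cc(C(=O)OC)c(OC(=O)OCC=C)c(OC(=O)OCC=C)c3OC(=O)OCC=C)[C@@H](C)CC[C@]12C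
F12 | step 4 | methyl 2,3,4-tris(allyloxycarbonyloxy)-5-{[(1R,2S,4aS,8aS)-1,2,4a-trimethyl-5-methylidenedecahydronaphthalen-1-yl]methyl}benzoate | C=C1CCC[C@H]2[C@](C)(Cc3cc(C(=O)OC)c(OC(=O)OCC=C)c(OC(=O)OCC=C)c3OC(=O)OCC=C)[C@@H](C)CC[C@]12C
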